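The numbers are made up; the result is computed.

A small charge of starting material, 0.60 M in theta, meets 0.150 M of protic impurity; the other flasks keep that impurity and raise the loading.

in all of them: protic impurity 0.150 M; time 5.0 d

| run | starting material |
|---|---|
| theta | 0.60 M |
| delta | 0.80 M |
| eta | 1.2 M |
| zeta | 2.0 M |
| epsilon | 3.0 M |

    starting material ⇌ target (K1 = 0.34, k1 = 2.1 × 10⁻⁶ s⁻¹)
    target ⇌ isomer of the product (K2 = 0.70, k2 = 3.5 × 10⁻⁵ s⁻¹)
    2 starting material → self-condensation product (k3 = 1.0 × 10⁻⁷ M⁻¹ s⁻¹)
    starting material + protic impurity → quenched substrate (k4 = 8.4 × 10⁻⁵ M⁻¹ s⁻¹)

- a species is counted by the starting material in it: one self-condensation product counts as two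
- for a step with 2 of a species take k times the square, and two of it per event
- "hardly changes" means that all values lie within two and a half points (for a concentration: within two and a half percent of the largest)
- run time (theta): 5.0 d

- [target] at the end for theta, delta, eta, zeta, epsilon, in this order
- how the row runs (falls, then rises / falls all the way / hardly changes / rises, then falls / rises all the way)

Go down the time scales in theta, fastest first. At the start, starting material goes 6.0 times faster into quenched substrate than into target, and with starting material held at its charge the impurity halves in 0.159 d. The impurity is the limiting reagent of that step, so you take its amount off at once and keep a usable charge of 0.450 M.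

Next, target passes into isomer of the product with a forward half-life of 0.229 d, shorter than the 0.969 d in which starting material and target relax by their own step. So I treat target and isomer as one pair, split by the second equilibrium constant. Target is a part of that pair, so the way back to starting material thins by target's share of it, and the relaxation half-life lengthens to 1.40 d. The run holds 3.57 such half-lives. At equilibrium target would hold 21.5% of the three forms.

Carry one number from this: the end yield on the usable charge, which is that equilibrium share times the part of the relaxation finished within the run, 19.7%.

Slowest comes self-condensation, with a first half-life at the charge of 96.5 d in theta and 19.3 d in epsilon, both longer than the run. My reckoning therefore gives 0.0887 M for theta and, leaving self-condensation out, 0.562 M as a figure for epsilon. Now score each shape by a ratio: for a rise, the usable charge of epsilon over that of theta; for a shape that starts by falling, the inverse of that; for a rise that turns over, the run over self-condensation's half-life in epsilon; for a flat row, one. The highest score gives rises all the way.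

The forecast reads 0.089 M, 0.126 M, 0.2 M, 0.342 M, 0.509 M, and rises all the way; of self-condensation it says “it bends the row slightly but cannot turn it over”. At epsilon it stands lower than my figure.

The flasks give 0.0874 M, 0.125 M, 0.199 M, 0.340 M, 0.506 M: rises all the way. At the end of theta the impurity stands at 0% of its charge and quenched substrate at 25.0% of the starting material charged. Theta's target is 19.4% of the usable charge, against the carried 19.7%. In epsilon that same 19.7% of the usable charge makes 0.562 M, while the flask holds less, 0.506 M, and 12.2% of its charge stands as self-condensation product.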